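## Structural features

Pilosanol B is a (2R,3S)-flavan-3-ol (rings A, C and B, the catechin configuration) whose ring A carbon C8 is joined through one methylene carbon to a hexasubstituted acylphloroglucinol, ring D. Counting around ring D from the methylene-bearing carbon D1, the substituents are OH (D2), methyl (D3), methoxy (D4), isobutyryl (D5) and OH (D6), so no ring D carbon is free and its three oxygens are differentiated. The stereocentres C2 (aryl-bearing, bonded to O1) and C3 (hydroxyl-bearing) are adjacent and trans, and C4 is a methylene group. Fragile elements are the seven free hydroxyl groups (six phenols, sensitive to air and base, with C2 epimerisation of free catechins in base), the acid-labile benzylic C2–O1 bond and electron-rich diarylmethane, and the enolisable aryl ketone. The real difficulty lies in the regiochemistry of two crowded arenes (ring A substituted at C4a, C8 and C8a with C6 left free; ring D fully substituted), in the anti relationship of the two oxygenated carbons, and in the congestion around C8a. The key step uses the fact that C8a sits between C8 and C4a: an open-chain (1R,2S)-1-aryl-2-alkoxy-3-arylpropan-1-ol carrying bromine at C8a can be closed by joining the C2 oxygen to C8a, so ring C forms at an arene carbon and neither stereocentre is touched. For this closure O3 is carried as a benzyl ether and not as a silyl ether: a silyl group next to the C2 alkoxide could migrate under carbonate at 110 °C and open a five-membered closure through O3, whereas benzyl cannot move, chelates in the reduction that sets C2, and leaves in the final hydrogenolysis.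

## Logic of the disconnections

**25 ⇒ 24.** The seven O–CH2Ph bonds (six phenolic, one at O3) are cut last. The free polyphenol tolerates neither base nor oxidants, so it should appear only in a neutral final step. The gain is that every earlier intermediate is a robust polyether. The demand is that H2/Pd cleaves only benzyl C–O bonds and spares the aryl ketone, the diarylmethane and the C2–O1 bond.

**24 ⇒ 23.** The O1–C8a bond is cut. It is the only ring C bond whose formation breaks no bond at C2 or C3. The gain is an acyclic chain whose two stereocentres can be set by acyclic stereocontrol. The demand is a C–O coupling at a bromide with two ortho substituents, a single free hydroxyl, and an O3 group that cannot migrate.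

**23 ⇒ 22.** The C2–H bond is cut, taking the carbinol back to a ketone. C2 can then be derived from C3 through a chelate between the carbonyl oxygen and the O3 ether. The gain is one stereocentre less and a ketone that arises by acyl substitution. The demand is hydride delivery to one face only and no reduction of the ring D ketone.

**22 ⇒ 19 + 21 (21 from 20).** The bond between C2 and the ring B carbon is cut. Ring B leaves as a simple aryl nucleophile and C2 becomes an amide carbon. The demand is single addition, no attack on the ring D ketone, and no loss of configuration at C3.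

**19 ⇒ 13 + 18.** The bond between the methylene carbon and D1 is cut. 18 has one free ring position, activated by three alkoxy groups, and 13 ionises to a benzylic cation stabilised by ortho and para alkoxy groups, so the site is fixed on both partners. The gain is two fragments of similar size with ring D complete. The demand is an acid mild enough to spare the benzyl ethers.

**13 ⇒ 12 ⇒ 11.** The bond between C8 and its exocyclic carbon is cut (formyl group, then its reduction). C8 is the remaining ring A position that is para to one alkoxy group and ortho to the other. The demand is attack at C8 and not at C6, with the amide and C3 intact.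

**11 ⇒ 10 ⇒ 5 + 9 (9 from 8, 8 from 6 + 7).** The C3–C4 bond is cut, after exchange of the amide nitrogen. C3 is then set by alkylation of a chiral glycolate enolate, and C2, C3 and O3 arrive together from 7. The demand is face-selective alkylation by a labile, electron-rich benzylic bromide and clean removal of the auxiliary.

**5 ⇒ 4 ⇒ 3 ⇒ 2 ⇒ 1.** The C4a–C4 bond and the two ring A O–benzyl bonds are cut. Bromine must be present from the start because C8a is meta to both oxygens and cannot be brominated later. The demand is formylation ortho to bromine and not between the two ethers.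

**18 ⇒ 17 ⇒ 16 ⇒ 14 + 15.** The O–methyl bond, two O–benzyl bonds and the D5–acyl bond are cut. 14 is symmetric, so acylation can give only one isomer, and the three hydroxyls of 16 differ in acidity, hindrance and chelation. The demand is that benzylation takes the para and the less hindered ortho hydroxyl and leaves the hydroxyl between acyl and methyl for methylation.

## Other disconnections considered

**Alternative 1:** The cut removes ring D: the bonds D1–D6, D2–D3 and D5–D6 are disconnected. This leads to the C8 siloxyalkyne of penta-O-benzylcatechin A1 and 3-methoxy-2-methylcyclobut-2-en-1-one A2. Heating would open A2 to a ketene intermediate that adds to the alkyne of A1. Ring opening and 6π closure would then give the phenol A3, which lacks only the acyl group.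
- In favour: both stereocentres would come from a natural flavan-3-ol of the chiral pool. On stereochemical security this alternative is better than the chosen plan, and it is probably shorter.
- In favour: the ring D pattern is dictated by the mechanism, which equals the control the chosen plan draws from the symmetry of 14. The free phenol of A3 lies next to the only open ring D carbon, so an O-acylation and Fries shift would place the acyl group without ambiguity.
- Against: A1 is an acid- and moisture-sensitive ynol silyl ether. It must be built at C8 of an advanced flavan (C8 against C6, several steps) and must survive long heating.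
- Against: acylation, a Fries shift on a hindered silylated resorcinol and two different deprotections still follow.
- Comparison: the benzannulation is a four-stage pericyclic cascade on a late intermediate, while the chosen closure is one bond formation with no stereochemical consequence. The alternative wins on stereocentres and step count; the chosen plan wins on the simplicity of the late steps.

**Alternative 2:** The cut is C3–C4 and O1–C2. Ring C would come from the ring A ortho-hydroxybenzyl alcohol A4 and the (E)-styrylboronate A5. A chiral phosphoric acid would dehydrate A4 to its ortho-quinone methide and hold it by hydrogen bonds. A5 would add with the boron-bearing carbon to the methylene and the benzylic carbon to oxygen, giving the 2,3-trans boronate A6. Oxidation of C–B with retention and hydrogenolysis would finish.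
- In favour: two bonds and both stereocentres form in one step, so it is more convergent and shorter than the chosen plan.
- In favour: ring A needs no bromine and is a phloroglucinol derivative, which is easier to assemble than the bromide of the chosen plan. The trans geometry follows from the E alkene.
- Against: the quinone methide has an unsubstituted methylene, so the catalyst alone must distinguish the alkene faces. A vinylboronate is a weak 2π donor, and a simple quinone methide tends to oligomerise.
- Against: the C8a phenol is crowded by the C8 benzyl group, and the enantioselectivity cannot be predicted for this substrate.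
- Comparison: the alternative is better on step economy. The chosen plan is better on absolute stereocontrol, since C3 comes from an auxiliary and C2 from a chelate. Both end with a hydrogenolysis; the alternative needs one more oxidation.

**Alternative 3:** The cut is C4–C4a and C3–O, with the 2,3-trans 2-aryl-3-(mesyloxymethyl)-2,3-dihydrobenzofuran A7 as retron. Ionisation of the primary mesylate in aqueous hexafluoroisopropanol would be assisted by the ring A carbon that becomes C4a. Water would open the phenonium ion at the secondary carbon with inversion, giving A8 with the free C3 hydroxyl.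
- In favour: ring A, with alkoxy groups ortho and para to the migrating carbon, is an excellent migrating group, and the step is stereospecific.
- In favour: only the hydrogenolysis remains after it, which equals the chosen plan after its key step, and no transition metal is needed.
- Against: water can open the phenonium ion at either carbon, and opening at the primary carbon only returns unrearranged alcohol.
- Against: the medium is acidic and strongly ionising, while A7 and A8 contain a benzylic C2–O1 bond and a diarylmethane that can ionise. Elimination to a chromene is a possible escape.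
- Against: an enantiopure trans dihydrobenzofuran carrying the ring D benzyl group must first be made, which is no shorter than making 23.
- Comparison: both closures create no new stereocentre. The chosen one leaves C2 and C3 untouched, while the alternative inverts C3 through a cationic intermediate. Step economy is about equal.

Key step: step 16

Assumptions and conventions:
- 6, 7, 14 and 20 are taken as commercial. 14 is used for ring D because its symmetry fixes the substitution pattern.
- Species that exist only until aqueous work-up (iminium salts, metal alkoxides, the chelated adduct of the amide) are treated as part of the mechanism. Reagents generated in the flask from a numbered compound (9, 21) are numbered.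
- Ring A carbons of open-chain intermediates are called by their future flavan numbers. Ring D carbons are D1–D6 as defined above.
- The (1R,2S) descriptors of 23 correspond to (2R,3S) in 24 and 25.

## Route

Step 1
Reactants: 1 5-bromobenzene-1,3-diol (5-bromoresorcinol)
Product: 2 1,3-bis(benzyloxy)-5-bromobenzene
Conditions: BnBr, K2CO3, DMF, 60 °C
Reagents that add atoms: benzyl bromide, BrCc1ccccc1
Why: Williamson ether synthesis on both phenols; the aryl bromide is inert to carbonate and the benzyl groups last until the final hydrogenolysis.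

Step 2
Reactants: 2 1,3-bis(benzyloxy)-5-bromobenzene
Product: 3 2,4-bis(benzyloxy)-6-bromobenzaldehyde
Conditions: POCl3, DMF, 0 → 80 °C; then H2O
Reagents that add atoms: N,N-dimethylformamide, CN(C)C=O; water, O
Why: Vilsmeier–Haack formylation; the two equivalent positions ortho to bromine are para to one ether and ortho to the other and should react before the position flanked by both ethers, as resorcinol diethers do. The aldehyde deactivates the ring against a second attack.

Step 3
Reactants: 3 2,4-bis(benzyloxy)-6-bromobenzaldehyde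
Product: 4 [2,4-bis(benzyloxy)-6-bromophenyl]methanol
Conditions: NaBH4, THF–MeOH, 0 °C
Reagents that add atoms: none
Why: Borohydride reduction of an aryl aldehyde; ethers and the aryl bromide are untouched.

Step 4
Reactants: 4 [2,4-bis(benzyloxy)-6-bromophenyl]methanol
Product: 5 1,5-bis(benzyloxy)-3-bromo-2-(bromomethyl)benzene
Conditions: PBr3, CH2Cl2, 0 °C; used crude at once
Reagents that add atoms: phosphorus tribromide, BrP(Br)Br
Why: Conversion of a benzylic alcohol into the bromide through its phosphite ester; the electron-rich bromide is labile and is therefore taken on without storage.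

Step 5
Reactants: 6 (4R)-4-benzyl-1,3-oxazolidin-2-one; 7 (benzyloxy)acetyl chloride
Product: 8 (4R)-4-benzyl-3-[(benzyloxy)acetyl]-1,3-oxazolidin-2-one
Conditions: n-BuLi, THF, −78 °C; then 7, −78 → 0 °C
Reagents that add atoms: none
Why: N-acylation of the lithiated oxazolidinone by an acid chloride, the standard entry to chiral glycolate imides.

Step 6
Reactants: 8 (4R)-4-benzyl-3-[(benzyloxy)acetyl]-1,3-oxazolidin-2-one; 5 1,5-bis(benzyloxy)-3-bromo-2-(bromomethyl)benzene
Product: 10 (4R)-4-benzyl-3-{(2S)-2-(benzyloxy)-3-[2,4-bis(benzyloxy)-6-bromophenyl]propanoyl}-1,3-oxazolidin-2-one, via sodium Z-enolate 9 (not isolated)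
Conditions: NaN(SiMe3)2, THF, −78 °C; then 5, −78 → −45 °C
Reagents that add atoms: none
Why: Evans-type asymmetric alkylation of a glycolate imide; the chelated sodium Z-enolate is shielded on one face by the C4 benzyl group of the (R)-auxiliary, so the benzylic bromide should enter from the other face and set the (S) centre that becomes C3. The activated benzylic bromide reacts below the temperature at which the enolate decomposes.

Step 7
Reactants: 10 (4R)-4-benzyl-3-{(2S)-2-(benzyloxy)-3-[2,4-bis(benzyloxy)-6-bromophenyl]propanoyl}-1,3-oxazolidin-2-one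
Product: 11 (2S)-2-(benzyloxy)-3-[2,4-bis(benzyloxy)-6-bromophenyl]-N-methoxy-N-methylpropanamide
Conditions: AlMe3, MeNHOMe·HCl, CH2Cl2, 0 °C → rt; then 0.5 M HCl
Reagents that add atoms: N,O-dimethylhydroxylamine hydrochloride, CNOC.Cl
Why: Weinreb amide formation by transamination of the imide with an aluminium amide; the α-centre is not enolised under these conditions and the auxiliary is recovered.

Step 8
Reactants: 11 (2S)-2-(benzyloxy)-3-[2,4-bis(benzyloxy)-6-bromophenyl]-N-methoxy-N-methylpropanamide
Product: 12 (2S)-2-(benzyloxy)-3-[4,6-bis(benzyloxy)-2-bromo-3-formylphenyl]-N-methoxy-N-methylpropanamide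
Conditions: POCl3, DMF, 0 → 70 °C; then H2O
Reagents that add atoms: N,N-dimethylformamide, CN(C)C=O; water, O
Why: Vilsmeier–Haack formylation; C8 is para to the C5 ether and ortho to the C7 ether, the second position of this kind in the resorcinol diether, whereas C6 lies between both ethers and is the position such ethers substitute last. The N-methoxy amide is a poor partner for POCl3 beside a large excess of DMF.

Step 9
Reactants: 12 (2S)-2-(benzyloxy)-3-[4,6-bis(benzyloxy)-2-bromo-3-formylphenyl]-N-methoxy-N-methylpropanamide
Product: 13 (2S)-2-(benzyloxy)-3-[4,6-bis(benzyloxy)-2-bromo-3-(hydroxymethyl)phenyl]-N-methoxy-N-methylpropanamide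
Conditions: NaBH4, THF–MeOH, 0 °C
Reagents that add atoms: none
Why: Borohydride reduction; an aldehyde is reduced far faster than an N-methoxy-N-methylamide.

Step 10
Reactants: 14 2-methylbenzene-1,3,5-triol (2,4,6-trihydroxytoluene); 15 2-methylpropanoyl chloride (isobutyryl chloride)
Product: 16 2-methyl-1-(2,4,6-trihydroxy-3-methylphenyl)propan-1-one
Conditions: AlCl3, PhNO2–CH2Cl2, 0 °C → rt; then ice, HCl
Reagents that add atoms: none
Why: Friedel–Crafts acylation; the two free ring positions of 14 are equivalent, so only one regioisomer can form, and the acyl group deactivates the ring against a second acylation.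

Step 11
Reactants: 16 2-methyl-1-(2,4,6-trihydroxy-3-methylphenyl)propan-1-one
Product: 17 1-[4,6-bis(benzyloxy)-2-hydroxy-3-methylphenyl]-2-methylpropan-1-one
Conditions: BnBr (2.1 equiv), K2CO3, DMF, rt
Reagents that add atoms: benzyl bromide, BrCc1ccccc1
Why: Selective Williamson etherification; the hydroxyl para to the ketone is the most acidic and the ortho hydroxyl next to the free ring position is the more accessible. The hydroxyl between acyl and methyl is hindered and chelated to the carbonyl and should remain.

Step 12
Reactants: 17 1-[4,6-bis(benzyloxy)-2-hydroxy-3-methylphenyl]-2-methylpropan-1-one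
Product: 18 1-[4,6-bis(benzyloxy)-2-methoxy-3-methylphenyl]-2-methylpropan-1-one
Conditions: MeI, K2CO3, DMF, 50 °C
Reagents that add atoms: iodomethane, CI
Why: O-methylation of the remaining chelated phenol under forcing Williamson conditions; this fixes the methoxy group between acyl and methyl as in ring D.

Step 13
Reactants: 13 (2S)-2-(benzyloxy)-3-[4,6-bis(benzyloxy)-2-bromo-3-(hydroxymethyl)phenyl]-N-methoxy-N-methylpropanamide; 18 1-[4,6-bis(benzyloxy)-2-methoxy-3-methylphenyl]-2-methylpropan-1-one
Product: 19 (2S)-2-(benzyloxy)-3-[4,6-bis(benzyloxy)-3-{[2,6-bis(benzyloxy)-4-methoxy-3-methyl-5-(2-methylpropanoyl)phenyl]methyl}-2-bromophenyl]-N-methoxy-N-methylpropanamide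
Conditions: Sc(OTf)3 (10 mol%), 18 (1.5 equiv), 4 Å MS, CH2Cl2, 0 °C → rt
Reagents that add atoms: none
Why: Friedel–Crafts benzylation; the Lewis acid ionises the benzylic alcohol to a cation stabilised by ortho and para alkoxy groups, which attacks the only free position of 18, activated by three alkoxy groups and meta to the acyl group. Excess 18 suppresses self-condensation of the cation.

Step 14
Reactants: 20 4-bromo-1,2-bis(benzyloxy)benzene; 19 (2S)-2-(benzyloxy)-3-[4,6-bis(benzyloxy)-3-{[2,6-bis(benzyloxy)-4-methoxy-3-methyl-5-(2-methylpropanoyl)phenyl]methyl}-2-bromophenyl]-N-methoxy-N-methylpropanamide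
Product: 22 (2S)-2-(benzyloxy)-3-[4,6-bis(benzyloxy)-3-{[2,6-bis(benzyloxy)-4-methoxy-3-methyl-5-(2-methylpropanoyl)phenyl]methyl}-2-bromophenyl]-1-[3,4-bis(benzyloxy)phenyl]propan-1-one, via aryl Grignard reagent 21 (not isolated)
Conditions: 20, Mg, THF, rt → 40 °C; then 19, THF, −20 → 0 °C; aq. NH4Cl
Reagents that add atoms: none
Why: Weinreb ketone synthesis; the chelated tetrahedral adduct prevents a second addition and releases the ketone only on work-up, so C3 is not epimerised. The ring D ketone, flanked by two ortho substituents and an isopropyl group, should not be attacked.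

Step 15
Reactants: 22 (2S)-2-(benzyloxy)-3-[4,6-bis(benzyloxy)-3-{[2,6-bis(benzyloxy)-4-methoxy-3-methyl-5-(2-methylpropanoyl)phenyl]methyl}-2-bromophenyl]-1-[3,4-bis(benzyloxy)phenyl]propan-1-one
Product: 23 (1R,2S)-2-(benzyloxy)-3-[4,6-bis(benzyloxy)-3-{[2,6-bis(benzyloxy)-4-methoxy-3-methyl-5-(2-methylpropanoyl)phenyl]methyl}-2-bromophenyl]-1-[3,4-bis(benzyloxy)phenyl]propan-1-ol
Conditions: Zn(BH4)2 (from ZnCl2 and NaBH4), Et2O–CH2Cl2, −20 → 0 °C
Reagents that add atoms: none
Why: Chelation-controlled (Cram chelate) reduction; zinc bridges the carbonyl oxygen and the O3 benzyl ether, and hydride enters from the face that carries the C3 hydrogen, which should give the (1R) carbinol and the anti 1,2-dioxygenated array. The hindered, unchelated ring D ketone should react much more slowly.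

Step 16
Reactants: 23 (1R,2S)-2-(benzyloxy)-3-[4,6-bis(benzyloxy)-3-{[2,6-bis(benzyloxy)-4-methoxy-3-methyl-5-(2-methylpropanoyl)phenyl]methyl}-2-bromophenyl]-1-[3,4-bis(benzyloxy)phenyl]propan-1-ol
Product: 24 (2R,3S)-3,5,7-tris(benzyloxy)-2-[3,4-bis(benzyloxy)phenyl]-8-{[2,6-bis(benzyloxy)-4-methoxy-3-methyl-5-(2-methylpropanoyl)phenyl]methyl}-3,4-dihydro-2H-chromene (hepta-O-benzyl pilosanol B)
Conditions: CuI (20 mol%), 3,4,7,8-tetramethyl-1,10-phenanthroline (40 mol%), Cs2CO3 (2 equiv), toluene, 110 °C, argon
Reagents that add atoms: none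
Why: Cs2CO3 converts the C2 hydroxyl into its alkoxide, which binds monovalent copper carrying the phenanthroline ligand. The C8a–Br bond, held beside the metal by the three-carbon chain, then adds oxidatively to give an aryl(alkoxo) trivalent copper species, a seven-membered metallacycle. Reductive elimination forms O1–C8a, closes the six-membered ring C by attack at the arene carbon (closure exo to the C–Br bond) and returns monovalent copper. The closest known reaction type is the Ullmann-type copper-catalysed intramolecular O-arylation of secondary alcohols by aryl bromides, which gives chromans. No stereocentre is formed: no bond at C2 or C3 is broken, so the (1R,2S) anti arrangement of 23 becomes the (2R,3S) 2,3-trans arrangement of 24. The step needs selectivity for the C2 oxygen and for six- over five-membered closure; both are secured because C2–OH is the only free hydroxyl and the O3 benzyl ether can neither migrate nor be arylated. Intramolecularity has to compensate for the two ortho substituents of the electron-rich bromide, and exclusion of oxygen keeps the benzylic alkoxide from being oxidised to the ketone.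

Step 17
Reactants: 24 hepta-O-benzyl pilosanol B
Product: 25 pilosanol B, 1-[3-{[(2R,3S)-2-(3,4-dihydroxyphenyl)-3,5,7-trihydroxy-3,4-dihydro-2H-chromen-8-yl]methyl}-2,4-dihydroxy-6-methoxy-5-methylphenyl]-2-methylpropan-1-one
Conditions: H2 (1 atm), Pd(OH)2/C, THF–MeOH, rt
Reagents that add atoms: none
Why: Catalytic hydrogenolysis of six aryl benzyl ethers and the C3 benzyl ether under neutral conditions; the acylphloroglucinol ketone, the diarylmethane and the C2–O1 bond of catechin-type flavans are expected to survive, and no base is present to epimerise C2.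

## Compound list

1 | 5-bromobenzene-1,3-diol (5-bromoresorcinol) | Oc1cc(O)cc(Br)c1 | starting material
2 | 1,3-bis(benzyloxy)-5-bromobenzene | Brc1cc(OCc2ccccc2)cc(OCc2ccccc2)c1 | intermediate
3 | 2,4-bis(benzyloxy)-6-bromobenzaldehyde | O=Cc1c(Br)cc(OCc2ccccc2)cc1OCc1ccccc1 | intermediate
4 | [2,4-bis(benzyloxy)-6-bromophenyl]methanol | OCc1c(Br)cc(OCc2ccccc2)cc1OCc1ccccc1 | intermediate
5 | 1,5-bis(benzyloxy)-3-bromo-2-(bromomethyl)benzene | BrCc1c(Br)cc(OCc2ccccc2)cc1OCc1ccccc1 | intermediate
6 | (4R)-4-benzyl-1,3-oxazolidin-2-one | O=C1N[C@H](Cc2ccccc2)CO1 | starting material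
7 | (benzyloxy)acetyl chloride | ClC(=O)COCc1ccccc1 | starting material
8 | (4R)-4-benzyl-3-[(benzyloxy)acetyl]-1,3-oxazolidin-2-one | O=C(COCc1ccccc1)N1[C@H](Cc2ccccc2)COC1=O | intermediate
9 | sodium (Z)-enolate of 8 | [Na+].[O-]/C(=C\OCc1ccccc1)N1[C@H](Cc2ccccc2)COC1=O | intermediate (formed in the flask, not isolated)
10 | (4R)-4-benzyl-3-{(2S)-2-(benzyloxy)-3-[2,4-bis(benzyloxy)-6-bromophenyl]propanoyl}-1,3-oxazolidin-2-one | O=C([C@@H](OCc1ccccc1)Cc1c(Br)cc(OCc2ccccc2)cc1OCc1ccccc1)N1[C@H](Cc2ccccc2)COC1=O | intermediate
11 | (2S)-2-(benzyloxy)-3-[2,4-bis(benzyloxy)-6-bromophenyl]-N-methoxy-N-methylpropanamide | CON(C)C(=O)[C@@H](OCc1ccccc1)Cc1c(Br)cc(OCc2ccccc2)cc1OCc1ccccc1 | intermediate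
12 | (2S)-2-(benzyloxy)-3-[4,6-bis(benzyloxy)-2-bromo-3-formylphenyl]-N-methoxy-N-methylpropanamide | CON(C)C(=O)[C@@H](OCc1ccccc1)Cc1c(Br)c(C=O)c(OCc2ccccc2)cc1OCc1ccccc1 | intermediate
13 | (2S)-2-(benzyloxy)-3-[4,6-bis(benzyloxy)-2-bromo-3-(hydroxymethyl)phenyl]-N-methoxy-N-methylpropanamide | CON(C)C(=O)[C@@H](OCc1ccccc1)Cc1c(Br)c(CO)c(OCc2ccccc2)cc1OCc1ccccc1 | intermediate
14 | 2-methylbenzene-1,3,5-triol (2,4,6-trihydroxytoluene) | Cc1c(O)cc(O)cc1O | starting material
15 | 2-methylpropanoyl chloride (isobutyryl chloride) | CC(C)C(=O)Cl | starting material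
16 | 2-methyl-1-(2,4,6-trihydroxy-3-methylphenyl)propan-1-one | CC(C)C(=O)c1c(O)cc(O)c(C)c1O | intermediate
17 | 1-[4,6-bis(benzyloxy)-2-hydroxy-3-methylphenyl]-2-methylpropan-1-one | CC(C)C(=O)c1c(O)c(C)c(OCc2ccccc2)cc1OCc1ccccc1 | intermediate
18 | 1-[4,6-bis(benzyloxy)-2-methoxy-3-methylphenyl]-2-methylpropan-1-one | COc1c(C)c(OCc2ccccc2)cc(OCc2ccccc2)c1C(=O)C(C)C | intermediate
19 | (2S)-2-(benzyloxy)-3-[4,6-bis(benzyloxy)-3-{[2,6-bis(benzyloxy)-4-methoxy-3-methyl-5-(2-methylpropanoyl)phenyl]methyl}-2-bromophenyl]-N-methoxy-N-methylpropanamide | CON(C)C(=O)[C@@H](OCc1ccccc1)Cc1c(Br)c(Cc2c(OCc3ccccc3)c(C)c(OC)c(C(=O)C(C)C)c2OCc2ccccc2)c(OCc2ccccc2)cc1OCc1ccccc1 | intermediate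
20 | 4-bromo-1,2-bis(benzyloxy)benzene | Brc1ccc(OCc2ccccc2)c(OCc2ccccc2)c1 | starting material
21 | [3,4-bis(benzyloxy)phenyl]magnesium bromide | Br[Mg]c1ccc(OCc2ccccc2)c(OCc2ccccc2)c1 | intermediate (formed in the flask, not isolated)
22 | (2S)-2-(benzyloxy)-3-[4,6-bis(benzyloxy)-3-{[2,6-bis(benzyloxy)-4-methoxy-3-methyl-5-(2-methylpropanoyl)phenyl]methyl}-2-bromophenyl]-1-[3,4-bis(benzyloxy)phenyl]propan-1-one | O=C(c1ccc(OCc2ccccc2)c(OCc2ccccc2)c1)[C@@H](OCc1ccccc1)Cc1c(Br)c(Cc2c(OCc3ccccc3)c(C)c(OC)c(C(=O)C(C)C)c2OCc2ccccc2)c(OCc2ccccc2)cc1OCc1ccccc1 | intermediate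
23 | (1R,2S)-2-(benzyloxy)-3-[4,6-bis(benzyloxy)-3-{[2,6-bis(benzyloxy)-4-methoxy-3-methyl-5-(2-methylpropanoyl)phenyl]methyl}-2-bromophenyl]-1-[3,4-bis(benzyloxy)phenyl]propan-1-ol | O[C@H](c1ccc(OCc2ccccc2)c(OCc2ccccc2)c1)[C@@H](OCc1ccccc1)Cc1c(Br)c(Cc2c(OCc3ccccc3)c(C)c(OC)c(C(=O)C(C)C)c2OCc2ccccc2)c(OCc2ccccc2)cc1OCc1ccccc1 | intermediate
24 | hepta-O-benzyl pilosanol B, (2R,3S)-3,5,7-tris(benzyloxy)-2-[3,4-bis(benzyloxy)phenyl]-8-{[2,6-bis(benzyloxy)-4-methoxy-3-methyl-5-(2-methylpropanoyl)phenyl]methyl}-3,4-dihydro-2H-chromene | COc1c(C)c(OCc4ccccc4)c(Cc2c(OCc4ccccc4)cc(OCc4ccccc4)c3c2O[C@H](c2ccc(OCc4ccccc4)c(OCc4ccccc4)c2)[C@@H](OCc4ccccc4)C3)c(OCc4ccccc4)c1C(=O)C(C)C | intermediate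
25 | pilosanol B | COc1c(C)c(O)c(Cc2c(O)cc(O)c3c2O[C@H](c2ccc(O)c(O)c2)[C@@H](O)C3)c(O)c1C(=O)C(C)C | target

## Step count and risks

Total: 17 steps. Longest linear sequence: 13 steps from 1 (steps 1–4, 6–9 and 13–17). Steps 10–12 (ring D) and step 5 (auxiliary) are side branches.

**Step 16 (key step).** The most likely failure is slow oxidative addition at the C8a–Br bond, which is flanked by two benzylic substituents on an electron-rich ring. During the long heating this would let oxidation of the benzylic alkoxide to the ketone or loss of bromine take over. A change of ligand or metal would be tried first. The fallback proper closes ring C before C8 is substituted, so the bromide has only one ortho substituent. It sets out from 11 and returns at 24.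
Addition of 21 to 11 would give the ketone (2S)-2-(benzyloxy)-1-[3,4-bis(benzyloxy)phenyl]-3-[2,4-bis(benzyloxy)-6-bromophenyl]propan-1-one F1. Reduction with Zn(BH4)2 as in step 15 would give the anti alcohol (1R,2S)-2-(benzyloxy)-1-[3,4-bis(benzyloxy)phenyl]-3-[2,4-bis(benzyloxy)-6-bromophenyl]propan-1-ol F2. The CuI coupling of step 16 would give the flavan (2R,3S)-3,5,7-tris(benzyloxy)-2-[3,4-bis(benzyloxy)phenyl]-3,4-dihydro-2H-chromene F3. Vilsmeier–Haack formylation at C8, the position not flanked by two benzyloxy groups, would give (2R,3S)-3,5,7-tris(benzyloxy)-2-[3,4-bis(benzyloxy)phenyl]-3,4-dihydro-2H-chromene-8-carbaldehyde F4. NaBH4 would give [(2R,3S)-3,5,7-tris(benzyloxy)-2-[3,4-bis(benzyloxy)phenyl]-3,4-dihydro-2H-chromen-8-yl]methanol F5. Sc(OTf)3-catalysed benzylation of 18 with F5, as in step 13, would give 24. The number of steps from 11 to 24 is unchanged.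

**Step 8.** The most likely failure is slow formylation at the crowded C8 position, so that forcing conditions are needed, under which the amide may be activated or C3 eroded. The second concern is partial attack at C6. The fallback moves the second formylation to an achiral stage without an amide, where harsher conditions and separation of regioisomers are acceptable. It sets out from 4 and 18 and returns at 19.
Sc(OTf)3-catalysed benzylation of 18 with 4 would give the diarylmethane 1-[2,4-bis(benzyloxy)-3-{[2,4-bis(benzyloxy)-6-bromophenyl]methyl}-6-methoxy-5-methylphenyl]-2-methylpropan-1-one F6. Vilsmeier–Haack formylation would give 4,6-bis(benzyloxy)-2-bromo-3-{[2,6-bis(benzyloxy)-4-methoxy-3-methyl-5-(2-methylpropanoyl)phenyl]methyl}benzaldehyde F7. NaBH4, which should leave the hindered ring D ketone, would give the alcohol 1-[2,4-bis(benzyloxy)-3-{[4,6-bis(benzyloxy)-2-bromo-3-(hydroxymethyl)phenyl]methyl}-6-methoxy-5-methylphenyl]-2-methylpropan-1-one F8. PBr3 would give the bromide 1-[2,4-bis(benzyloxy)-3-{[4,6-bis(benzyloxy)-2-bromo-3-(bromomethyl)phenyl]methyl}-6-methoxy-5-methylphenyl]-2-methylpropan-1-one F9. Alkylation of enolate 9 with F9 as in step 6 would give the imide (4R)-4-benzyl-3-{(2S)-2-(benzyloxy)-3-[4,6-bis(benzyloxy)-3-{[2,6-bis(benzyloxy)-4-methoxy-3-methyl-5-(2-methylpropanoyl)phenyl]methyl}-2-bromophenyl]propanoyl}-1,3-oxazolidin-2-one F10. Transamination as in step 7 would give 19.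

**Step 13.** The most likely failure is that the benzylic cation is consumed by self-condensation, or benzyl ethers ionise, before the hindered position of 18 between two benzyloxy groups reacts. The fallback uses the much more nucleophilic free diphenol. It sets out from 18 and returns at 19.
Hydrogenolysis of 18 (H2, Pd/C) would give 1-(4,6-dihydroxy-2-methoxy-3-methylphenyl)-2-methylpropan-1-one F11. Its position between two hydroxyl groups should couple with 13 under catalytic acid to give the diphenol (2S)-2-(benzyloxy)-3-[4,6-bis(benzyloxy)-2-bromo-3-{[2,6-dihydroxy-4-methoxy-3-methyl-5-(2-methylpropanoyl)phenyl]methyl}phenyl]-N-methoxy-N-methylpropanamide F12. Benzylation of both phenols (BnBr, K2CO3, DMF) would give 19.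

**Step 7.** The most likely failure is attack of the aluminium amide on the ring carbonyl of the oxazolidinone, with opening of the auxiliary, because the acyl carbonyl is α-branched and flanked by a bulky arylmethyl group. The fallback separates cleavage and amide formation. It sets out from 10 and returns at 11.
LiOH with H2O2, whose hydroperoxide anion attacks the exocyclic carbonyl, would give the acid (2S)-2-(benzyloxy)-3-[2,4-bis(benzyloxy)-6-bromophenyl]propanoic acid F13. Coupling with MeNHOMe·HCl (EDC·HCl, HOBt, iPr2NEt) would give 11.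

## Further compounds

F1 | step 16 | (2S)-2-(benzyloxy)-1-[3,4-bis(benzyloxy)phenyl]-3-[2,4-bis(benzyloxy)-6-bromophenyl]propan-1-one | O=C(c1ccc(OCc2ccccc2)c(OCc2ccccc2)c1)[C@@H](OCc1ccccc1)Cc1c(Br)cc(OCc2ccccc2)cc1OCc1ccccc1
F2 | step 16 | (1R,2S)-2-(benzyloxy)-1-[3,4-bis(benzyloxy)phenyl]-3-[2,4-bis(benzyloxy)-6-bromophenyl]propan-1-ol | O[C@H](c1ccc(OCc2ccccc2)c(OCc2ccccc2)c1)[C@@H](OCc1ccccc1)Cc1c(Br)cc(OCc2ccccc2)cc1OCc1ccccc1
F3 | step 16 | (2R,3S)-3,5,7-tris(benzyloxy)-2-[3,4-bis(benzyloxy)phenyl]-3,4-dihydro-2H-chromene (penta-O-benzyl-(+)-catechin) | c1c(OCc4ccccc4)cc(OCc4ccccc4)c2c1O[C@H](c1ccc(OCc4ccccc4)c(OCc4ccccc4)c1)[C@@H](OCc4ccccc4)C2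
F4 | step 16 | (2R,3S)-3,5,7-tris(benzyloxy)-2-[3,4-bis(benzyloxy)phenyl]-3,4-dihydro-2H-chromene-8-carbaldehyde | O=Cc1c(OCc4ccccc4)cc(OCc4ccccc4)c2c1O[C@H](c1ccc(OCc4ccccc4)c(OCc4ccccc4)c1)[C@@H](OCc4ccccc4)C2
F5 | step 16 | [(2R,3S)-3,5,7-tris(benzyloxy)-2-[3,4-bis(benzyloxy)phenyl]-3,4-dihydro-2H-chromen-8-yl]methanol | OCc1c(OCc4ccccc4)cc(OCc4ccccc4)c2c1O[C@H](c1ccc(OCc4ccccc4)c(OCc4ccccc4)c1)[C@@H](OCc4ccccc4)C2
F6 | step 8 | 1-[2,4-bis(benzyloxy)-3-{[2,4-bis(benzyloxy)-6-bromophenyl]methyl}-6-methoxy-5-methylphenyl]-2-methylpropan-1-one | COc1c(C)c(OCc4ccccc4)c(Cc2c(Br)cc(OCc4ccccc4)cc2OCc2ccccc2)c(OCc4ccccc4)c1C(=O)C(C)C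
F7 | step 8 | 4,6-bis(benzyloxy)-2-bromo-3-{[2,6-bis(benzyloxy)-4-methoxy-3-methyl-5-(2-methylpropanoyl)phenyl]methyl}benzaldehyde | COc1c(C)c(OCc4ccccc4)c(Cc2c(Br)c(C=O)c(OCc4ccccc4)cc2OCc2ccccc2)c(OCc4ccccc4)c1C(=O)C(C)C
F8 | step 8 | 1-[2,4-bis(benzyloxy)-3-{[4,6-bis(benzyloxy)-2-bromo-3-(hydroxymethyl)phenyl]methyl}-6-methoxy-5-methylphenyl]-2-methylpropan-1-one | COc1c(C)c(OCc4ccccc4)c(Cc2c(Br)c(CO)c(OCc4ccccc4)cc2OCc2ccccc2)c(OCc4ccccc4)c1C(=O)C(C)C
F9 | step 8 | 1-[2,4-bis(benzyloxy)-3-{[4,6-bis(benzyloxy)-2-bromo-3-(bromomethyl)phenyl]methyl}-6-methoxy-5-methylphenyl]-2-methylpropan-1-one | COc1c(C)c(OCc4ccccc4)c(Cc2c(Br)c(CBr)c(OCc4ccccc4)cc2OCc2ccccc2)c(OCc4ccccc4)c1C(=O)C(C)C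
F10 | step 8 | (4R)-4-benzyl-3-{(2S)-2-(benzyloxy)-3-[4,6-bis(benzyloxy)-3-{[2,6-bis(benzyloxy)-4-methoxy-3-methyl-5-(2-methylpropanoyl)phenyl]methyl}-2-bromophenyl]propanoyl}-1,3-oxazolidin-2-one | O=C([C@@H](OCc1ccccc1)Cc1c(Br)c(Cc2c(OCc3ccccc3)c(C)c(OC)c(C(=O)C(C)C)c2OCc2ccccc2)c(OCc2ccccc2)cc1OCc1ccccc1)N1[C@H](Cc2ccccc2)COC1=O
F11 | step 13 | 1-(4,6-dihydroxy-2-methoxy-3-methylphenyl)-2-methylpropan-1-one | COc1c(C)c(O)cc(O)c1C(=O)C(C)C
F12 | step 13 | (2S)-2-(benzyloxy)-3-[4,6-bis(benzyloxy)-2-bromo-3-{[2,6-dihydroxy-4-methoxy-3-methyl-5-(2-methylpropanoyl)phenyl]methyl}phenyl]-N-methoxy-N-methylpropanamide | CON(C)C(=O)[C@@H](OCc1ccccc1)Cc1c(Br)c(Cc2c(O)c(C)c(OC)c(C(=O)C(C)C)c2O)c(OCc2ccccc2)cc1OCc1ccccc1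
F13 | step 7 | (2S)-2-(benzyloxy)-3-[2,4-bis(benzyloxy)-6-bromophenyl]propanoic acid | OC(=O)[C@@H](OCc1ccccc1)Cc1c(Br)cc(OCc2ccccc2)cc1OCc1ccccc1
A1 | alternative 1 | penta-O-benzylcatechin carrying a 3-(triisopropylsilyloxy)prop-2-yn-1-yl group at C8 (siloxyalkyne) | CC(C)[Si](OC#CCc1c(OCc4ccccc4)cc(OCc4ccccc4)c2c1O[C@H](c1ccc(OCc4ccccc4)c(OCc4ccccc4)c1)[C@@H](OCc4ccccc4)C2)(C(C)C)C(C)C
A2 | alternative 1 | 3-methoxy-2-methylcyclobut-2-en-1-one | COC1=C(C)C(=O)C1
A3 | alternative 1 | penta-O-benzylcatechin carrying at C8 a [6-hydroxy-4-methoxy-3-methyl-2-(triisopropylsilyloxy)phenyl]methyl group | COc1cc(O)c(Cc2c(OCc4ccccc4)cc(OCc4ccccc4)c3c2O[C@H](c2ccc(OCc4ccccc4)c(OCc4ccccc4)c2)[C@@H](OCc4ccccc4)C3)c(O[Si](C(C)C)(C(C)C)C(C)C)c1C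
A4 | alternative 2 | 1-[2,4-bis(benzyloxy)-3-{[4,6-bis(benzyloxy)-2-hydroxy-3-(hydroxymethyl)phenyl]methyl}-6-methoxy-5-methylphenyl]-2-methylpropan-1-one (ring A ortho-hydroxybenzyl alcohol) | OCc1c(O)c(Cc2c(OCc4ccccc4)c(C)c(OC)c(C(=O)C(C)C)c2OCc2ccccc2)c(OCc4ccccc4)cc1OCc1ccccc1
A5 | alternative 2 | (E)-2-[3,4-bis(benzyloxy)styryl]-4,4,5,5-tetramethyl-1,3,2-dioxaborolane | CC1(C)OB(/C=C/c2ccc(OCc3ccccc3)c(OCc3ccccc3)c2)OC1(C)C
A6 | alternative 2 | hexa-O-benzyl 2,3-trans flavan with a pinacolboryl group at C3 | COc1c(C)c(OCc4ccccc4)c(Cc2c(OCc4ccccc4)cc(OCc4ccccc4)c3c2O[C@H](c2ccc(OCc4ccccc4)c(OCc4ccccc4)c2)[C@@H](B2OC(C)(C)C(C)(C)O2)C3)c(OCc4ccccc4)c1C(=O)C(C)C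
A7 | alternative 3 | 2,3-trans 2-[3,4-bis(benzyloxy)phenyl]-4,6-bis(benzyloxy)-7-(ring D benzyl)-2,3-dihydrobenzofuran-3-ylmethyl methanesulfonate | COc1c(C)c(OCc4ccccc4)c(Cc2c(OCc4ccccc4)cc(OCc4ccccc4)c3c2O[C@H](c2ccc(OCc4ccccc4)c(OCc4ccccc4)c2)[C@H]3COS(C)(=O)=O)c(OCc4ccccc4)c1C(=O)C(C)C
A8 | alternative 3 | hexa-O-benzyl pilosanol B (free C3 hydroxyl) | COc1c(C)c(OCc4ccccc4)c(Cc2c(OCc4ccccc4)cc(OCc4ccccc4)c3c2O[C@H](c2ccc(OCc4ccccc4)c(OCc4ccccc4)c2)[C@@H](O)C3)c(OCc4ccccc4)c1C(=O)C(C)C
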